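## Structural features

The target is a trans-2,3-dihydroflavonol: benzene ring A is fused to a dihydropyranone ring C (O1, C2, C3, C4), and a 4-hydroxyphenyl ring B sits on C2. Ring A is pentasubstituted: the C5 hydroxyl is hydrogen-bonded to the C4 carbonyl, C7 carries a methoxy group, C8 carries a 3-methylbut-2-enyl (prenyl) chain next to O1, and only C6 bears hydrogen. The two stereocentres are adjacent: C2 (R, a benzylic ether carbon) and C3 (R, a secondary carbinol α to the ketone), with aryl and hydroxyl trans. Three parts are fragile. The C2–O1 bond opens under base (enolization at C3, then β-elimination) and under acid (a quinone-methide-like cation supported by the 4'-oxygen). The α-ketol can tautomerize through an enediol. The prenyl olefin rules out hydrogenolysis, strong acids and electrophilic oxidants. The real difficulty is to fix C2 and C3 absolutely in a ring that tends to open, on a ring A whose three oxygens must be told apart and whose prenyl group must sit at C8. The key step uses the α-ketol of ring C: the C4 ketone and C3 carbinol are the 1,2-shift isomer of a 3-hydroxy-2,3-dihydrobenzofuran-3-carbaldehyde in which C2 is bonded to the carbinol carbon (future C4) and the formyl carbon is the future C3.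

## Logic of the disconnections

19 to 18. The last bond cut is the O–Si bond on the ring B oxygen. That phenol must stay masked through alkylation, carbene, enolate and Lewis acid steps, and a silyl group can be removed at the end without base. The forward step must stay non-basic so that ring C does not open.

18 to 17. The O–CH3 bond at O5 is cut. This makes the two ring A methoxy groups of 17 equal, so ring A can come from symmetrical 1. The forward step must cleave only the methoxy group peri to the carbonyl; chelation to the C4 ketone provides that.

17 to 16. The C2–C3 bond is cut and C2 is reconnected to C4, a retro α-ketol shift. Ring C becomes a five-membered ring with a quaternary carbinol, which can be made with full stereocontrol from a planar enolate. The forward step must move C2 and not the ring A carbon, must run through a chelate so that the carbinol configuration is relayed to C3, and must not ionize the tertiary benzylic hydroxyl.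

16 to 15. Only the oxidation level changes: the formyl C–H goes back to an ester C–O bond. The ester is what the earlier steps produce. The forward reduction must stop at the aldehyde.

15 to 14. The C3–O bond of the tertiary carbinol is cut. The hydroxyl is introduced on an enolate, where the C2 aryl group decides the face. The forward step must oxygenate before the enolate expels the ring oxygen.

14 to 13. The C2–C3 bond of the dihydrobenzofuran is cut between the benzylic ether carbon and a carbene carbon. This opens the ring to an acyclic aryl diazoacetate and places the origin of all chirality in one catalytic step. The forward step must choose the benzylic methylene over other C–H bonds and one of its two hydrogens.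

13 to 11 to 10. The diazo group goes back to a ketone and the ketone to a secondary alcohol. No skeletal bond is cut. The gain is that 10 carries the oxidation pattern delivered by the aryl–carbon bond formation below.

10 to 5 and 9. The benzylic O–CH2 bond is cut. Rings A and B separate, and the junction is a plain phenol alkylation. The forward step must alkylate the phenol and not the secondary alcohol of 5.

9 to 8 to 7 to 6. The benzylic C–Br bond, a carbinol C–H bond and the O–Si bond are cut in turn, leading back to commercial 6.

5 to 3 and 4. The bond between ring A and the side-chain carbon is cut at the carbon ortho to the phenol. The two-carbon unit then comes from 4 in one step. The forward step must be ortho-specific and acid-free because of the ortho-prenyl phenol.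

3 to 1 and 2. The aryl–CH2 bond of the prenyl group is cut. Both ortho positions of 1 are equivalent, so a single ortho C-alkylation places the prenyl group next to the future O1. The forward step must favour ortho C-alkylation over O- and para-alkylation.

## Other disconnections considered

Alternative 1: The cut runs through C2–C3 and the C3–O bond of an allyl ether; O1–C8a is closed later by displacement of fluoride.
- Forward key step: 2-diazo-1-[2-fluoro-4,6-dimethoxy-3-(3-methylbut-2-enyl)phenyl]ethanone A2, prop-2-en-1-ol A3 and 4-formylphenyl 2,2-dimethylpropanoate A4 would combine under Rh2(OAc)4 (dirhodium tetraacetate) and a chiral phosphoric acid. The rhodium carbene is intercepted by the alcohol as an oxonium ylide, which adds in aldol fashion to the acid-activated aldehyde. The product would be (2R,3R)-1-[2-fluoro-4,6-dimethoxy-3-(3-methylbut-2-enyl)phenyl]-3-hydroxy-2-(prop-2-enyloxy)-3-[4-(2,2-dimethylpropanoyloxy)phenyl]propan-1-one A1, with both stereocentres set and no ring formed.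
- In favour: three fragments meet in one catalytic step, C2 and C3 are made together at the final oxidation level, and no skeletal rearrangement is needed.
- Against: the anti adduct must win over plain O–H insertion for a di-ortho-substituted aryl ketone carbene. Ring closure needs nucleophilic aromatic substitution on a fluoroarene with one acyl activator and two methoxy donors; the base and heat required invite retro-aldol cleavage of A1 and epimerization α to the ketone. Ring A must come from a fluoroarene on which prenyl and acyl groups again have to be placed regioselectively. A2 needs a diazomethane-type reagent. Deallylation, ester cleavage and demethylation follow.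
- Comparison: in structure it builds the same two centres, but in an open chain that must still be cyclized under conditions hostile to them; the chosen plan creates C3 inside a closed ring. In mechanism both key steps stretch a known reaction class to a new substrate; this one is the equal of the chosen plan there and the better one in convergence. In step economy it is about equal (shorter longest sequence, longer endgame).

Alternative 2: The cut is C3–C4.
- Forward key step: a carbene from a chiral aminoindanol-based triazolium salt would add to the ring A aldehyde of prop-2-enyl 3-[2-formyl-3,5-dimethoxy-6-(3-methylbut-2-enyl)phenoxy]-3-[4-(methoxymethoxy)phenyl]-2-oxopropanoate A6. The acyl anion equivalent attacks the ketone of the keto ester (6-exo), closing ring C. The acidic C2–H of A6 equilibrates, so one C2 configuration is drained (dynamic kinetic resolution). The product would be prop-2-enyl (2R,3R)-3-hydroxy-5,7-dimethoxy-2-[4-(methoxymethoxy)phenyl]-8-(3-methylbut-2-enyl)-4-oxochromane-3-carboxylate A5.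
- In favour: intramolecular crossed benzoin closure to 3-hydroxychroman-4-ones is an established catalytic reaction type, and it delivers ketone and carbinol at the right oxidation level. On precedent for the ring-forming event it is better than the chosen plan.
- Against: the C3 ester is an auxiliary. Its removal by deallylation and decarboxylation passes through an enediol, erases the C3 centre just made, and leaves the final C3 configuration to thermodynamic protonation with C2 exposed to epimerization. A6 is a labile α-aryloxy ketone reached by alkylating a hindered phenol. The di-ortho-substituted aldehyde is a slow partner for a bulky carbene. Three deprotecting operations follow.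
- Comparison: in structure both plans close the same ring with the same ketol, this one by cyclization at C3–C4, the chosen one by ring expansion at C2–C3. In mechanism this one is ahead on precedent and behind on stereochemical economy, since the chosen plan relays an existing centre to C3 and discards none. Step counts are about equal.

Alternative 3: Two bonds are cut, O1–C8a and C4–C4a, so ring C is stitched from a ring A aryne and a three-carbon hydroxy ester.
- Forward key step: CsF would free the aryne from 3,5-dimethoxy-2-(3-methylbut-2-enyl)-6-(trimethylsilyl)phenyl trifluoromethanesulfonate A8. The alkoxide of methyl (2R,3R)-3-hydroxy-2-(methoxymethoxy)-3-[4-(methoxymethoxy)phenyl]propanoate A9 adds at C8a, away from the C5 methoxy group, and the aryl anion at C4a attacks the ester. The product would be (2R,3R)-5,7-dimethoxy-3-(methoxymethoxy)-2-[4-(methoxymethoxy)phenyl]-8-(3-methylbut-2-enyl)chroman-4-one A7.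
- In favour: it is the most convergent plan. Both stereocentres are imported in A9 and not touched in the annulation. A8 could be drawn from phenol 3 in about three steps. In step economy it is better than the chosen plan.
- Against: the aryne has a prenyl group beside the carbon to be attacked, which hinders the alkoxide and offers an intramolecular ene pathway. The aryl anion can be quenched by proton transfer from the acidic C–H next to the ester before it acylates. Under fluoride the product, with C3–H α to the new ketone, can open by β-elimination of O1 and lose both centres. The anti hydroxy ester costs more steps than a syn diol. Two acetal cleavages and the demethylation follow.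
- Comparison: in structure it forms no stereocentre in the key step, which is an advantage over the chosen plan. In mechanism the annulation is known for phenoxide and salicylate partners but not for a secondary benzylic alkoxide on a hindered, alkene-bearing aryne, so its risk is of the same order as that of the chosen key step. It is shorter overall.

Key step: step 12

Remarks before the steps:
- **Check of the structures.** The descriptors (2R,3R) for 19 and 17 and (2R,3S) for 16 agree with the drawn configurations; nothing needs correction. C2 is S in 14 and R from 15 on without any change in space, because the C3 substituent outranks the aryl group once it bears oxygen.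
- **Design of precursor 16.**
  - The ring B oxygen carries triisopropylsilyl instead of a smaller silyl group. A smaller aryl silyl ether is at risk in the phenoxide alkylation (step 6), with DBU (step 8) and with MgI2 (step 13). The bulkier group has the same donor strength and comes off with buffered fluoride.
  - The tertiary hydroxyl is free and anti to ring B. Only the bidentate hydroxy aldehyde gives the chelate that relays configuration to C3, and a wrong C3 cannot be repaired later, because equilibration of the product at C2 would then lead to the enantiomer.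
  - 16 is made just before use and is not chromatographed.
  - The shift is run with a hindered pyridine so that it proceeds from the scandium alkoxide and not beside free CF3SO3H, which would ionize the tertiary benzylic hydroxyl and aromatize the ring to a benzofuran.
- **Catalyst.** The enantiomer of Rh2(PTTL)4 that delivers the (2S) ester 14 is used; one calibration run on this di-ortho-substituted substrate settles the choice.
- **Numbering.** Metal alkoxides, enolates and catalyst-bound species are treated as reactive forms of the numbered compounds and are not numbered.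

## Steps

Step 1
Reactants: 1 3,5-dimethoxyphenol; 2 1-bromo-3-methylbut-2-ene
Product: 3 3,5-dimethoxy-2-(3-methylbut-2-enyl)phenol
Conditions: NaH, toluene, 0 °C → rt
Reagents that add atoms: none
Why: C-alkylation of the sodium phenoxide contact ion pair in a non-polar solvent goes to the ortho carbon, and the two ortho positions of 1 are equivalent. The para carbon is flanked by two methoxy groups and is less accessible.

Step 2
Reactants: 3 3,5-dimethoxy-2-(3-methylbut-2-enyl)phenol; 4 ethyl 2-oxoacetate (ethyl glyoxylate)
Product: 5 ethyl 2-hydroxy-2-[2-hydroxy-4,6-dimethoxy-3-(3-methylbut-2-enyl)phenyl]acetate (racemic)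
Conditions: EtMgBr, Et2O, 0 °C; solvent changed to toluene; then 4, 0 °C → rt; aq. NH4Cl
Reagents that add atoms: none
Why: Ortho-specific Friedel–Crafts hydroxyalkylation of a magnesium phenoxide: magnesium binds the aldehyde of 4 and delivers it through a six-membered transition state to the only free ortho carbon. No Brønsted acid is present, so the ortho-prenyl phenol does not cyclize; the new carbinol centre is racemic and is removed in step 7.

Step 3
Reactants: 6 4-hydroxybenzaldehyde
Product: 7 4-[tri(propan-2-yl)silyloxy]benzaldehyde
Conditions: iPr3SiCl, imidazole, DMF, rt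
Reagents that add atoms: chlorotri(propan-2-yl)silane, CC(C)[Si](Cl)(C(C)C)C(C)C
Why: Standard silylation of a phenol; the bulky silyl ether tolerates the basic and Lewis acidic steps that follow.

Step 4
Reactants: 7 4-[tri(propan-2-yl)silyloxy]benzaldehyde
Product: 8 {4-[tri(propan-2-yl)silyloxy]phenyl}methanol
Conditions: NaBH4, MeOH, 0 °C
Reagents that add atoms: none
Why: Hydride reduction of an aromatic aldehyde; the aryl silyl ether is inert.

Step 5
Reactants: 8 {4-[tri(propan-2-yl)silyloxy]phenyl}methanol
Product: 9 [4-(bromomethyl)phenoxy]tri(propan-2-yl)silane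
Conditions: CBr4, PPh3, CH2Cl2, 0 °C; used at once
Reagents that add atoms: tetrabromomethane, BrC(Br)(Br)Br
Why: Appel reaction under neutral conditions, suited to an electron-rich benzylic bromide that would not survive acid.

Step 6
Reactants: 5 ethyl 2-hydroxy-2-[2-hydroxy-4,6-dimethoxy-3-(3-methylbut-2-enyl)phenyl]acetate; 9 [4-(bromomethyl)phenoxy]tri(propan-2-yl)silane
Product: 10 ethyl 2-hydroxy-2-[4,6-dimethoxy-3-(3-methylbut-2-enyl)-2-({4-[tri(propan-2-yl)silyloxy]phenyl}methoxy)phenyl]acetate (racemic)
Conditions: K2CO3, acetone, 40 °C
Reagents that add atoms: none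
Why: Williamson ether synthesis: carbonate deprotonates only the phenol, so the reactive benzylic bromide alkylates the phenoxide and not the secondary alcohol.

Step 7
Reactants: 10 ethyl 2-hydroxy-2-[4,6-dimethoxy-3-(3-methylbut-2-enyl)-2-({4-[tri(propan-2-yl)silyloxy]phenyl}methoxy)phenyl]acetate
Product: 11 ethyl 2-[4,6-dimethoxy-3-(3-methylbut-2-enyl)-2-({4-[tri(propan-2-yl)silyloxy]phenyl}methoxy)phenyl]-2-oxoacetate
Conditions: Dess–Martin periodinane, NaHCO3, CH2Cl2, 0 °C → rt
Reagents that add atoms: none
Why: Dess–Martin oxidation of a secondary benzylic alcohol to the α-keto ester; the buffered, non-acidic oxidant leaves the prenyl olefin, the silyl ether and the electron-rich ring alone.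

Step 8
Reactants: 11 ethyl 2-[4,6-dimethoxy-3-(3-methylbut-2-enyl)-2-({4-[tri(propan-2-yl)silyloxy]phenyl}methoxy)phenyl]-2-oxoacetate
Product: 13 ethyl 2-diazo-2-[4,6-dimethoxy-3-(3-methylbut-2-enyl)-2-({4-[tri(propan-2-yl)silyloxy]phenyl}methoxy)phenyl]acetate, via tosylhydrazone 12 (not isolated)
Conditions: TsNHNH2, EtOH, 70 °C; evaporate; then DBU, CH2Cl2, 0 °C → rt
Reagents that add atoms: 4-methylbenzenesulfonohydrazide, Cc1ccc(cc1)S(=O)(=O)NN
Why: Bamford–Stevens-type diazo formation: the activated keto group condenses with the sulfonylhydrazide, and base then expels sulfinate from the hydrazone anion. The ester stabilizes the aryl diazoacetate.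

Step 9
Reactants: 13 ethyl 2-diazo-2-[4,6-dimethoxy-3-(3-methylbut-2-enyl)-2-({4-[tri(propan-2-yl)silyloxy]phenyl}methoxy)phenyl]acetate
Product: 14 ethyl (2S,3R)-4,6-dimethoxy-7-(3-methylbut-2-enyl)-2-{4-[tri(propan-2-yl)silyloxy]phenyl}-2,3-dihydro-1-benzofuran-3-carboxylate
Conditions: Rh2(PTTL)4 (dirhodium tetrakis[N-phthaloyl-tert-leucinate], 1 mol %, the enantiomer that gives the 2S ester), toluene, −60 → −20 °C
Reagents that add atoms: none
Why: Intramolecular rhodium-carbene 1,5 C–H insertion into the benzylic ether methylene; the chiral carboxylate ligands select one of the two enantiotopic hydrogens and so set C2 (the cis ester is expected, but C3 is erased in step 10). The methylene, activated by oxygen and by the 4-silyloxyphenyl ring, should outcompete the O-methyl C–H, and the prenyl olefin is meta to the carbene carbon and cannot be reached.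

Step 10
Reactants: 14 ethyl (2S,3R)-4,6-dimethoxy-7-(3-methylbut-2-enyl)-2-{4-[tri(propan-2-yl)silyloxy]phenyl}-2,3-dihydro-1-benzofuran-3-carboxylate
Product: 15 ethyl (2R,3S)-3-hydroxy-4,6-dimethoxy-7-(3-methylbut-2-enyl)-2-{4-[tri(propan-2-yl)silyloxy]phenyl}-2,3-dihydro-1-benzofuran-3-carboxylate
Conditions: KN(SiMe3)2, THF, −78 °C; then 3-phenyl-2-(phenylsulfonyl)oxaziridine, −78 °C; aq. NH4Cl
Reagents that add atoms: 3-phenyl-2-(phenylsulfonyl)oxaziridine, O=S(=O)(c1ccccc1)N1OC1c1ccccc1
Why: Enolate hydroxylation with a sulfonyloxaziridine: the potassium enolate is planar at C3 and takes oxygen on the face opposite the C2 aryl group, which places the hydroxyl anti to ring B. Low temperature and a fast oxidant are meant to outrun β-elimination of the ring oxygen; the sulfonyl oxaziridine leaves the prenyl olefin alone.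

Step 11
Reactants: 15 ethyl (2R,3S)-3-hydroxy-4,6-dimethoxy-7-(3-methylbut-2-enyl)-2-{4-[tri(propan-2-yl)silyloxy]phenyl}-2,3-dihydro-1-benzofuran-3-carboxylate
Product: 16 (2R,3S)-3-hydroxy-4,6-dimethoxy-7-(3-methylbut-2-enyl)-2-{4-[tri(propan-2-yl)silyloxy]phenyl}-2,3-dihydro-1-benzofuran-3-carbaldehyde
Conditions: iBu2AlH (2.5 equiv), CH2Cl2, −78 °C; MeOH at −78 °C, then aq. sodium potassium tartrate; crude product used directly
Reagents that add atoms: none
Why: Partial reduction of an α-hydroxy ester: the aluminium alkoxide of the tertiary hydroxyl chelates the tetrahedral intermediate, which persists at −78 °C and releases the aldehyde only on quenching. Neither stereocentre is touched.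

Step 12
Reactants: 16 (2R,3S)-3-hydroxy-4,6-dimethoxy-7-(3-methylbut-2-enyl)-2-{4-[tri(propan-2-yl)silyloxy]phenyl}-2,3-dihydro-1-benzofuran-3-carbaldehyde
Product: 17 (2R,3R)-3-hydroxy-5,7-dimethoxy-8-(3-methylbut-2-enyl)-2-{4-[tri(propan-2-yl)silyloxy]phenyl}-2,3-dihydro-4H-chromen-4-one
Conditions: Sc(OSO2CF3)3 (0.2 equiv), 2,6-di-tert-butylpyridine (0.4 equiv), 4 Å molecular sieves, CH2Cl2, −20 °C → rt
Reagents that add atoms: none
Why: Proposed new method: trivalent scandium binds the tertiary hydroxyl (as its alkoxide, the hindered pyridine taking up the CF3SO3H released) and the formyl oxygen of 16 in a five-membered chelate, which holds the O–C–C=O unit syn-periplanar and sets the ring bond from the carbinol carbon to C2 parallel to the aldehyde π* orbital; C2 then shifts suprafacially to the formyl carbon while the alkoxide becomes the C4 carbonyl (α-ketol, or acyloin, rearrangement). The closest known reaction type is the Lewis-acid α-ketol rearrangement of tertiary α-hydroxy aldehydes with ring expansion, which has not been applied to 3-hydroxy-2,3-dihydrobenzofuran-3-carbaldehydes. Ring C is not closed by a cyclization: it arises by one-carbon ring expansion, the five-membered O1–C2–C(OH)–C4a–C8a ring taking up the exocyclic formyl carbon as C3 through a three-centre bridged transition state. C2 migrates with retention, so its configuration comes unchanged from step 9; the new C3 centre is controlled by the carbinol configuration relayed through the chelate, and with the hydroxyl anti to ring B, C2 lies on the aldehyde face that gives 3R, the 2,3-trans ketol. Three selectivities are needed: the shifting group has to be C2 and not the ring A carbon C4a, the shift has to outrun ionization of the tertiary benzylic hydroxyl, and the chelated facial course has to hold because C3 is not corrected by later equilibration. The first rests on the high migratory aptitude of an oxygen-substituted benzylic carbon carrying a 4-silyloxyphenyl donor and on the fact that only C2 migration gives an aryl ketone conjugated with ring A. The second rests on the α-formyl group, which disfavours a cation at the carbinol carbon, and on the acid-free medium; the third on the bidentate hydroxy aldehyde itself.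

Step 13
Reactants: 17 (2R,3R)-3-hydroxy-5,7-dimethoxy-8-(3-methylbut-2-enyl)-2-{4-[tri(propan-2-yl)silyloxy]phenyl}-2,3-dihydro-4H-chromen-4-one
Product: 18 (2R,3R)-3,5-dihydroxy-7-methoxy-8-(3-methylbut-2-enyl)-2-{4-[tri(propan-2-yl)silyloxy]phenyl}-2,3-dihydro-4H-chromen-4-one
Conditions: MgI2·OEt2 (3 equiv), THF, 50 °C; aq. NH4Cl
Reagents that add atoms: none
Why: Chelation-directed demethylation: magnesium bridges the C4 carbonyl and the peri methoxy oxygen, and iodide removes that methyl group by SN2 attack; the C7 methoxy group has no such activation. The mild Lewis acid leaves the prenyl olefin and silyl ether alone, and no base is present that could open ring C.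

Step 14
Reactants: 18 (2R,3R)-3,5-dihydroxy-7-methoxy-8-(3-methylbut-2-enyl)-2-{4-[tri(propan-2-yl)silyloxy]phenyl}-2,3-dihydro-4H-chromen-4-one
Product: 19 (2R,3R)-3,5-dihydroxy-2-(4-hydroxyphenyl)-7-methoxy-8-(3-methylbut-2-enyl)-2,3-dihydro-4H-chromen-4-one
Conditions: Bu4NF, AcOH (1:1), THF, 0 °C
Reagents that add atoms: none
Why: Fluoride cleaves the aryl O–Si bond; acetic acid keeps the medium from turning basic, so neither enolization with ring opening nor aerial oxidation to the flavonol should occur.

## Compound list

1 | 3,5-dimethoxyphenol | COc1cc(O)cc(OC)c1 | starting material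
2 | 1-bromo-3-methylbut-2-ene | CC(C)=CCBr | starting material
3 | 3,5-dimethoxy-2-(3-methylbut-2-enyl)phenol | COc1cc(O)c(CC=C(C)C)c(OC)c1 | intermediate
4 | ethyl 2-oxoacetate (ethyl glyoxylate) | CCOC(=O)C=O | starting material
5 | ethyl 2-hydroxy-2-[2-hydroxy-4,6-dimethoxy-3-(3-methylbut-2-enyl)phenyl]acetate (racemic) | CCOC(=O)C(O)c1c(O)c(CC=C(C)C)c(OC)cc1OC | intermediate
6 | 4-hydroxybenzaldehyde | O=Cc1ccc(O)cc1 | starting material
7 | 4-[tri(propan-2-yl)silyloxy]benzaldehyde | CC(C)[Si](Oc1ccc(C=O)cc1)(C(C)C)C(C)C | intermediate
8 | {4-[tri(propan-2-yl)silyloxy]phenyl}methanol | CC(C)[Si](Oc1ccc(CO)cc1)(C(C)C)C(C)C | intermediate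
9 | [4-(bromomethyl)phenoxy]tri(propan-2-yl)silane | CC(C)[Si](Oc1ccc(CBr)cc1)(C(C)C)C(C)C | intermediate
10 | ethyl 2-hydroxy-2-[4,6-dimethoxy-3-(3-methylbut-2-enyl)-2-({4-[tri(propan-2-yl)silyloxy]phenyl}methoxy)phenyl]acetate (racemic) | CCOC(=O)C(O)c1c(OCc2ccc(O[Si](C(C)C)(C(C)C)C(C)C)cc2)c(CC=C(C)C)c(OC)cc1OC | intermediate
11 | ethyl 2-[4,6-dimethoxy-3-(3-methylbut-2-enyl)-2-({4-[tri(propan-2-yl)silyloxy]phenyl}methoxy)phenyl]-2-oxoacetate | CCOC(=O)C(=O)c1c(OCc2ccc(O[Si](C(C)C)(C(C)C)C(C)C)cc2)c(CC=C(C)C)c(OC)cc1OC | intermediate
12 | ethyl 2-[4,6-dimethoxy-3-(3-methylbut-2-enyl)-2-({4-[tri(propan-2-yl)silyloxy]phenyl}methoxy)phenyl]-2-[(4-methylphenyl)sulfonylhydrazinylidene]acetate | CCOC(=O)C(=NNS(=O)(=O)c1ccc(C)cc1)c1c(OCc2ccc(O[Si](C(C)C)(C(C)C)C(C)C)cc2)c(CC=C(C)C)c(OC)cc1OC | intermediate (not isolated)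
13 | ethyl 2-diazo-2-[4,6-dimethoxy-3-(3-methylbut-2-enyl)-2-({4-[tri(propan-2-yl)silyloxy]phenyl}methoxy)phenyl]acetate | CCOC(=O)C(=[N+]=[N-])c1c(OCc2ccc(O[Si](C(C)C)(C(C)C)C(C)C)cc2)c(CC=C(C)C)c(OC)cc1OC | intermediate
14 | ethyl (2S,3R)-4,6-dimethoxy-7-(3-methylbut-2-enyl)-2-{4-[tri(propan-2-yl)silyloxy]phenyl}-2,3-dihydro-1-benzofuran-3-carboxylate | COc1cc(OC)c2c(c1CC=C(C)C)O[C@H](c1ccc(O[Si](C(C)C)(C(C)C)C(C)C)cc1)[C@@H]2C(=O)OCC | intermediate
15 | ethyl (2R,3S)-3-hydroxy-4,6-dimethoxy-7-(3-methylbut-2-enyl)-2-{4-[tri(propan-2-yl)silyloxy]phenyl}-2,3-dihydro-1-benzofuran-3-carboxylate | COc1cc(OC)c2c(c1CC=C(C)C)O[C@H](c1ccc(O[Si](C(C)C)(C(C)C)C(C)C)cc1)[C@]2(O)C(=O)OCC | intermediate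
16 | (2R,3S)-3-hydroxy-4,6-dimethoxy-7-(3-methylbut-2-enyl)-2-{4-[tri(propan-2-yl)silyloxy]phenyl}-2,3-dihydro-1-benzofuran-3-carbaldehyde | COc1cc(OC)c2c(c1CC=C(C)C)O[C@H](c1ccc(O[Si](C(C)C)(C(C)C)C(C)C)cc1)[C@]2(O)C=O | intermediate
17 | (2R,3R)-3-hydroxy-5,7-dimethoxy-8-(3-methylbut-2-enyl)-2-{4-[tri(propan-2-yl)silyloxy]phenyl}-2,3-dihydro-4H-chromen-4-one | COc1cc(OC)c2c(c1CC=C(C)C)O[C@H](c1ccc(O[Si](C(C)C)(C(C)C)C(C)C)cc1)[C@@H](O)C2=O | intermediate
18 | (2R,3R)-3,5-dihydroxy-7-methoxy-8-(3-methylbut-2-enyl)-2-{4-[tri(propan-2-yl)silyloxy]phenyl}-2,3-dihydro-4H-chromen-4-one | COc1cc(O)c2c(c1CC=C(C)C)O[C@H](c1ccc(O[Si](C(C)C)(C(C)C)C(C)C)cc1)[C@@H](O)C2=O | intermediate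
19 | (2R,3R)-3,5-dihydroxy-2-(4-hydroxyphenyl)-7-methoxy-8-(3-methylbut-2-enyl)-2,3-dihydro-4H-chromen-4-one | COc1cc(O)c2c(c1CC=C(C)C)O[C@H](c1ccc(O)cc1)[C@@H](O)C2=O | target

## Step count and least certain steps

Total step count: 14. Longest linear sequence: 12 steps (6 → 7 → 8 → 9 → 10 → 11 → 13 → 14 → 15 → 16 → 17 → 18 → 19); the ring A branch from 1 joins at step 6.

Step 12 (key step, Proposed new method). The most likely failures are migration of the ring A carbon instead of C2, and ionization of the tertiary benzylic hydroxyl followed by loss of the C2 proton; both are encouraged by the very electron-rich ring A. Leakage through an unchelated transition state would also deliver the wrong configuration at C3. The fallback uses the established chalcone epoxide route to dihydroflavonols; it sets out from 3 and comes back at 19.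
- Phenol 3 would be protected with chloromethyl methyl ether and iPr2NEt as 1-(methoxymethoxy)-3,5-dimethoxy-2-(3-methylbut-2-enyl)benzene F1.
- Directed ortho-lithiation between the acetal and methoxy oxygens (n-BuLi, THF, 0 °C) and acylation with N-methoxy-N-methylacetamide would give 1-[2-(methoxymethoxy)-4,6-dimethoxy-3-(3-methylbut-2-enyl)phenyl]ethanone F2.
- Claisen–Schmidt condensation (KOH, EtOH) with commercial 4-(methoxymethoxy)benzaldehyde would give (E)-1-[2-(methoxymethoxy)-4,6-dimethoxy-3-(3-methylbut-2-enyl)phenyl]-3-[4-(methoxymethoxy)phenyl]prop-2-en-1-one F3.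
- Juliá–Colonna epoxidation (poly-L-leucine, urea–H2O2, DBU, THF; the antipodal polymer if the sense of induction is the opposite) attacks only the enone and would give [(2R,3S)-3-[4-(methoxymethoxy)phenyl]oxiran-2-yl][2-(methoxymethoxy)-4,6-dimethoxy-3-(3-methylbut-2-enyl)phenyl]methanone F4.
- Dilute HCl in MeOH would remove both acetals; the freed phenol opens the epoxide at the benzylic carbon with inversion (6-endo) to (2R,3R)-3-hydroxy-2-(4-hydroxyphenyl)-5,7-dimethoxy-8-(3-methylbut-2-enyl)-2,3-dihydro-4H-chromen-4-one F5.
- MgI2·OEt2 as in step 13 would then give 19.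

Step 9. What may go wrong is competing insertion into the O-methyl C–H on the other side of the carbene, and erosion of enantioselectivity. The second ortho substituent twists the carbene away from the geometry for which the catalyst is established, and the electron-rich benzylic ether may react in a stepwise hydride-transfer manner. The fallback avoids the carbene; it sets out from 11 and comes back at 15. Irradiation of 11 (365 nm, degassed benzene) should cause hydrogen transfer from the benzylic ether methylene to the excited keto oxygen and closure of the resulting 1,5-biradical (Norrish–Yang cyclization). This gives the hydroxy ester directly as a racemic mixture of diastereomers. The isomer with hydroxyl anti to aryl, racemic ethyl (2R*,3S*)-3-hydroxy-4,6-dimethoxy-7-(3-methylbut-2-enyl)-2-{4-[tri(propan-2-yl)silyloxy]phenyl}-2,3-dihydro-1-benzofuran-3-carboxylate F6, would be separated and resolved by preparative chromatography on a chiral stationary phase to give 15.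

Step 10. What may go wrong is β-elimination of the ring oxygen from the enolate (ring opening) before oxygen transfer, and addition of the enolate to the sulfonimine by-product. The fallback replaces the free enolate by a trapped one; it sets out from 14 and comes back at 15. Deprotonation with LiN(iPr)2 in the presence of Me3SiCl at −78 °C (internal quench) would give (2R)-3-[ethoxy(trimethylsilyloxy)methylidene]-4,6-dimethoxy-7-(3-methylbut-2-enyl)-2-{4-[tri(propan-2-yl)silyloxy]phenyl}-2,3-dihydro-1-benzofuran F7. Rubottom oxidation with one equivalent of dimethyldioxirane at −78 °C should oxidize the ketene acetal, which is far more nucleophilic than the prenyl olefin, anti to the aryl group. Mild acidic methanol then frees 15.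

Step 8. What may go wrong is slow or incomplete condensation at a keto group shielded by two ortho substituents. The fallback avoids that condensation; it sets out from 10 and comes back at 13. Acetylation (Ac2O, DMAP, pyridine) would give ethyl 2-acetoxy-2-[4,6-dimethoxy-3-(3-methylbut-2-enyl)-2-({4-[tri(propan-2-yl)silyloxy]phenyl}methoxy)phenyl]acetate F8. Reductive removal of the α-acetoxy group with samarium diiodide (SmI2, THF, MeOH, −78 °C) would give ethyl 2-[4,6-dimethoxy-3-(3-methylbut-2-enyl)-2-({4-[tri(propan-2-yl)silyloxy]phenyl}methoxy)phenyl]acetate F9. Regitz diazo transfer (4-acetamidobenzenesulfonyl azide, DBU, MeCN) would then give 13.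

Step 1. What may go wrong is O-alkylation, attack at the para carbon and double alkylation, all of which lower the share of the ortho product. The fallback is fully regiocontrolled; it sets out from 1 and comes back at 3. O-Allylation (allyl bromide, K2CO3, acetone) would give 1,3-dimethoxy-5-(prop-2-enyloxy)benzene F10. Claisen rearrangement (N,N-diethylaniline, 190 °C) can only go to an ortho carbon and would give 3,5-dimethoxy-2-(prop-2-enyl)phenol F11. Cross-metathesis with 2-methylbut-2-ene and the second-generation Grubbs catalyst RuCl2(=CHPh)(PCy3)(H2IMes) would give 3.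

Step 11. What may go wrong is over-reduction to the diol, or a premature aluminium-induced shift if the mixture warms before quenching. The fallback separates reduction and oxidation; it sets out from 15 and comes back at 16. LiBH4 in THF would give (2R,3R)-3-(hydroxymethyl)-4,6-dimethoxy-7-(3-methylbut-2-enyl)-2-{4-[tri(propan-2-yl)silyloxy]phenyl}-2,3-dihydro-1-benzofuran-3-ol F12. Parikh–Doering oxidation (SO3·pyridine, DMSO, iPr2NEt) oxidizes only the primary alcohol and would give 16.

## Further compounds

F1 | step 12 | 1-(methoxymethoxy)-3,5-dimethoxy-2-(3-methylbut-2-enyl)benzene | COCOc1cc(OC)cc(OC)c1CC=C(C)C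
F2 | step 12 | 1-[2-(methoxymethoxy)-4,6-dimethoxy-3-(3-methylbut-2-enyl)phenyl]ethanone | CC(=O)c1c(OCOC)c(CC=C(C)C)c(OC)cc1OC
F3 | step 12 | (E)-1-[2-(methoxymethoxy)-4,6-dimethoxy-3-(3-methylbut-2-enyl)phenyl]-3-[4-(methoxymethoxy)phenyl]prop-2-en-1-one | COCOc1ccc(/C=C/C(=O)c2c(OCOC)c(CC=C(C)C)c(OC)cc2OC)cc1
F4 | step 12 | [(2R,3S)-3-[4-(methoxymethoxy)phenyl]oxiran-2-yl][2-(methoxymethoxy)-4,6-dimethoxy-3-(3-methylbut-2-enyl)phenyl]methanone | O=C(c1c(OCOC)c(CC=C(C)C)c(OC)cc1OC)[C@@H]1O[C@H]1c1ccc(OCOC)cc1
F5 | step 12 | (2R,3R)-3-hydroxy-2-(4-hydroxyphenyl)-5,7-dimethoxy-8-(3-methylbut-2-enyl)-2,3-dihydro-4H-chromen-4-one | COc1cc(OC)c2c(c1CC=C(C)C)O[C@H](c1ccc(O)cc1)[C@@H](O)C2=O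
F6 | step 9 | racemic ethyl (2R*,3S*)-3-hydroxy-4,6-dimethoxy-7-(3-methylbut-2-enyl)-2-{4-[tri(propan-2-yl)silyloxy]phenyl}-2,3-dihydro-1-benzofuran-3-carboxylate | COc1cc(OC)c2c(c1CC=C(C)C)O[C@H](c1ccc(O[Si](C(C)C)(C(C)C)C(C)C)cc1)[C@]2(O)C(=O)OCC.COc1cc(OC)c2c(c1CC=C(C)C)O[C@@H](c1ccc(O[Si](C(C)C)(C(C)C)C(C)C)cc1)[C@@]2(O)C(=O)OCC
F7 | step 10 | (2R)-3-[ethoxy(trimethylsilyloxy)methylidene]-4,6-dimethoxy-7-(3-methylbut-2-enyl)-2-{4-[tri(propan-2-yl)silyloxy]phenyl}-2,3-dihydro-1-benzofuran (double-bond geometry not defined) | COc1cc(OC)c2c(c1CC=C(C)C)O[C@H](c1ccc(O[Si](C(C)C)(C(C)C)C(C)C)cc1)C2=C(OCC)O[Si](C)(C)C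
F8 | step 8 | ethyl 2-acetoxy-2-[4,6-dimethoxy-3-(3-methylbut-2-enyl)-2-({4-[tri(propan-2-yl)silyloxy]phenyl}methoxy)phenyl]acetate (racemic) | CCOC(=O)C(OC(C)=O)c1c(OCc2ccc(O[Si](C(C)C)(C(C)C)C(C)C)cc2)c(CC=C(C)C)c(OC)cc1OC
F9 | step 8 | ethyl 2-[4,6-dimethoxy-3-(3-methylbut-2-enyl)-2-({4-[tri(propan-2-yl)silyloxy]phenyl}methoxy)phenyl]acetate | CCOC(=O)Cc1c(OCc2ccc(O[Si](C(C)C)(C(C)C)C(C)C)cc2)c(CC=C(C)C)c(OC)cc1OC
F10 | step 1 | 1,3-dimethoxy-5-(prop-2-enyloxy)benzene | C=CCOc1cc(OC)cc(OC)c1
F11 | step 1 | 3,5-dimethoxy-2-(prop-2-enyl)phenol | C=CCc1c(O)cc(OC)cc1OC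
F12 | step 11 | (2R,3R)-3-(hydroxymethyl)-4,6-dimethoxy-7-(3-methylbut-2-enyl)-2-{4-[tri(propan-2-yl)silyloxy]phenyl}-2,3-dihydro-1-benzofuran-3-ol | COc1cc(OC)c2c(c1CC=C(C)C)O[C@H](c1ccc(O[Si](C(C)C)(C(C)C)C(C)C)cc1)[C@]2(O)CO
A1 | alternative 1 | (2R,3R)-1-[2-fluoro-4,6-dimethoxy-3-(3-methylbut-2-enyl)phenyl]-3-hydroxy-2-(prop-2-enyloxy)-3-[4-(2,2-dimethylpropanoyloxy)phenyl]propan-1-one | COc1cc(OC)c(C(=O)[C@H](OCC=C)[C@H](O)c2ccc(OC(=O)C(C)(C)C)cc2)c(F)c1CC=C(C)C
A2 | alternative 1 | 2-diazo-1-[2-fluoro-4,6-dimethoxy-3-(3-methylbut-2-enyl)phenyl]ethanone | COc1cc(OC)c(C(=O)C=[N+]=[N-])c(F)c1CC=C(C)C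
A3 | alternative 1 | prop-2-en-1-ol | C=CCO
A4 | alternative 1 | 4-formylphenyl 2,2-dimethylpropanoate | CC(C)(C)C(=O)Oc1ccc(C=O)cc1
A5 | alternative 2 | prop-2-enyl (2R,3R)-3-hydroxy-5,7-dimethoxy-2-[4-(methoxymethoxy)phenyl]-8-(3-methylbut-2-enyl)-4-oxochromane-3-carboxylate | COc1cc(OC)c2c(c1CC=C(C)C)O[C@H](c1ccc(OCOC)cc1)[C@@](C(=O)OCC=C)(O)C2=O
A6 | alternative 2 | prop-2-enyl 3-[2-formyl-3,5-dimethoxy-6-(3-methylbut-2-enyl)phenoxy]-3-[4-(methoxymethoxy)phenyl]-2-oxopropanoate | C=CCOC(=O)C(=O)C(Oc1c(C=O)c(OC)cc(OC)c1CC=C(C)C)c1ccc(OCOC)cc1
A7 | alternative 3 | (2R,3R)-5,7-dimethoxy-3-(methoxymethoxy)-2-[4-(methoxymethoxy)phenyl]-8-(3-methylbut-2-enyl)chroman-4-one | COc1cc(OC)c2c(c1CC=C(C)C)O[C@H](c1ccc(OCOC)cc1)[C@@H](OCOC)C2=O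
A8 | alternative 3 | 3,5-dimethoxy-2-(3-methylbut-2-enyl)-6-(trimethylsilyl)phenyl trifluoromethanesulfonate | COc1cc(OC)c([Si](C)(C)C)c(OS(=O)(=O)C(F)(F)F)c1CC=C(C)C
A9 | alternative 3 | methyl (2R,3R)-3-hydroxy-2-(methoxymethoxy)-3-[4-(methoxymethoxy)phenyl]propanoate | O[C@H](c1ccc(OCOC)cc1)[C@@H](OCOC)C(=O)OC
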